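The readings are simulated for substances that don't exist, noise included.

Time buys less and less in the amber flask: between 80.0 min and 150 min its target rose by 7.2 percentage points, but between 150 min and 240 min by 2.5 points, and we must choose what to do at 4.0 h.

| flask | substrate | coupling partner | temperature | remark | time |
|---|---|---|---|---|---|
| amber | 0.050 M | 0.035 M | 25 °C | the very flask that is asked about, followed so far |  |
| violet | 0.050 M | 0.070 M | 25 °C | run made earlier |  |
| flask | 0.050 M | 0.0350 M | 25 °C |  | 4.0 h |

| run | time / min | target / % | substrate / % |
|---|---|---|---|
| amber | 20.0 | 15.9 | 82.3 |
| amber | 30.0 | 20.7 | 76.6 |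
| amber | 50.0 | 29.8 | 66.8 |
| amber | 80.0 | 37.3 | 57.8 |
| amber | 150 | 44.5 | 45.9 |
| amber | 240 | 47.0 | 40.1 |
| violet | 3.00 | 5.3 | 92.7 |
| violet | 10.0 | 18.0 | 80.0 |
| violet | 20.0 | 30.3 | 67.5 |
| violet | 25.0 | 35.3 | 62.7 |
| violet | 40.0 | 46.9 | 48.8 |
| violet | 50.0 | 51.9 | 42.8 |

(each reading ± 0.5 percentage points)

- east: at 4.0 h raise the temperature by 20 K, then wait 80 min
- north: at 4.0 h add substrate, 50.0% of the amount charged, then wait 80 min
- south: change nothing and wait 80 min more
- south-west: at 4.0 h add coupling partner, 50.0% of the amount charged, then wait 80 min

* target, in percent of the substrate first charged, at 4.0 h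
* what to do for the largest gain in target; "none" if nothing gains more than 2 percentage points (east / north / south / south-west / none)
* target present, in percent of the substrate first charged, after east
* target present, in percent of the substrate first charged, after south

- what is added takes up no volume worth counting
- the earlier runs do not show what temperature does; that part of a forecast is a guess
- a reading or a percentage of target counts all its forms, free or not

We fold the charges of the amber flask into one number, the ceiling, which is coupling partner charged over substrate charged, 70.0%. Taking one partner per substrate, it is the share of the substrate that can react, so the partner is the limiting reagent. The amber flask has lost 59.9% of its substrate at 240 min, which leaves room of 10.1% under the ceiling. Adding 50.0% of partner lifts the ratio to 105%, whereas added substrate leaves the ceiling, reckoned on the substrate first charged, where it stands, so we choose south-west.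

One number is not enough, though. In the amber readings the shortfall, substrate lost minus target, grew from 9.60% at 150 min to 12.9% at 240 min, a gain of 3.3 points against the target's 2.5 points. We therefore take the reading 47.0% as the present target and expect south to stay within 2 points of it; for east, the runs do not show what temperature does, and we merely guess a loss.

The forecast gives 47%, chooses south-west, and puts east at 39% and south at 46.5%, and it says of the flask at 4.0 h: “Formation now barely offsets decay”.

The flask gives 46.7%, best option south-west, south 45.9% and east 26.9%.

    substrate + coupling partner ⇌ target (K = 74.0 M⁻¹, k = 0.00550 M⁻¹ s⁻¹, Ea = 51.0 kJ mol⁻¹, ΔH = 28.0 kJ mol⁻¹)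
    target → over-reaction product (k = 4.00 × 10⁻⁴ s⁻¹, Ea = 91.0 kJ mol⁻¹)
    crystals ⇌ target, rate k3*(cs3 - [target]) while solid is left; crystals form when [target] > cs3 (solubility = 1.00 mM, k = 0.00650 s⁻¹)
    (constants at 25 °C)

Dissolved target has a half-life of 29 min by the path to over-reaction product alone, short against 4.0 h. Under the ceiling of 70.0%, the flask at 4.0 h holds 60.9% of the substrate charged as target, crystals counted in, and over-reaction product, and its remaining partner accounts for 9.06% on the same scale. The neighbour flask, the same recipe with 0.0088 M of partner, has a ceiling of 17.6%, and there at 4.0 h target and over-reaction product together reach 16.5%.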